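The route rests on cutting the C2–C3 bond of the 2H-pyran ring. C2, the gem-dimethyl carbon on the ring oxygen O1, is a tertiary α-aryloxy centre, exactly the radical left when a fibrate-type aryloxyisobutyric acid loses CO2; C3=C4 is a styrene conjugated to the trioxygenated benzene ring. In one operation, photoredox/cobaloxime catalysis expels CO2, closes the pyran by 6-endo attack of the C2 radical on the terminal vinyl carbon (C3) and restores the C3=C4 alkene with release of H2. The precursor is a 2-(2-vinylaryloxy)-2-methylpropanoic acid that already carries the acetyl, hydroxy and methoxy groups; the benzoyl unit is added last by Claisen-type acylation.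

Key step: step 4

Remark: the target has no stereocentre, and its only ring alkene is necessarily cis, so no stereocontrol is needed. It is drawn as the diketo tautomer but should exist largely as the chelated enol.

Step 1
Reactants: 1 2',4'-dihydroxy-6'-methoxyacetophenone; 2 ethyl 2-bromo-2-methylpropanoate
Product: 3 ethyl 2-(4-acetyl-3-hydroxy-5-methoxyphenoxy)-2-methylpropanoate
Conditions: K2CO3 (1.5 equiv), 2 (1.5 equiv), DMF, 70 °C
Reagents that add atoms: ethyl 2-bromo-2-methylpropanoate (compound 2), CCOC(=O)C(C)(C)Br
Why: Williamson-type O-alkylation under fibrate conditions should occur only at the 4-OH, which is para to the acetyl group, more acidic and not hydrogen-bonded, while the chelated 2-OH stays free.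

Step 2
Reactants: 3 ethyl 2-(4-acetyl-3-hydroxy-5-methoxyphenoxy)-2-methylpropanoate
Product: 4 ethyl 2-(4-acetyl-3-hydroxy-2-iodo-5-methoxyphenoxy)-2-methylpropanoate
Conditions: N-iodosuccinimide (1.05 equiv), TFA (10 mol%), MeCN, 0 °C to rt, dark
Reagents that add atoms: N-iodosuccinimide, O=C1CCC(=O)N1I
Why: Electrophilic aromatic iodination is expected ortho to the free chelated phenol, at the carbon between OH and the aryloxy ether, as is usual for 2-hydroxy-4,6-dialkoxyacetophenones, and one equivalent of reagent limits di-iodination.

Step 3
Reactants: 4 ethyl 2-(4-acetyl-3-hydroxy-2-iodo-5-methoxyphenoxy)-2-methylpropanoate; 5 4,4,5,5-tetramethyl-2-vinyl-1,3,2-dioxaborolane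
Product: 7 2-(4-acetyl-2-ethenyl-3-hydroxy-5-methoxyphenoxy)-2-methylpropanoic acid, via vinyl ethyl ester 6 (not isolated)
Conditions: 5 (1.5 equiv), Pd(OAc)2 (3 mol%), SPhos (6 mol%), K3PO4 (3 equiv), dioxane/H2O 4:1, 80 °C; then LiOH·H2O (5 equiv), MeOH, 50 °C; cold 1 M HCl to pH 3
Reagents that add atoms: 4,4,5,5-tetramethyl-2-vinyl-1,3,2-dioxaborolane (compound 5), C=CB1OC(C)(C)C(C)(C)O1; lithium hydroxide, [Li+].[OH-] (supplies the OH oxygen of the acid)
Why: Suzuki–Miyaura vinylation with a bulky biarylphosphine ligand should tolerate the di-ortho-substituted, electron-rich iodide and the free phenol, and the ethyl ester is then saponified in the same flask.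

Step 4
Reactants: 7 2-(4-acetyl-2-ethenyl-3-hydroxy-5-methoxyphenoxy)-2-methylpropanoic acid
Product: 8 1-(5-hydroxy-7-methoxy-2,2-dimethyl-2H-chromen-6-yl)ethan-1-one
Conditions: Ir[dF(CF3)ppy]2(dtbbpy)PF6 (1 mol%), Co(dmgH)2(py)Cl (3 mol%), K2HPO4 (20 mol%), degassed MeCN/H2O 9:1 (0.02 M), blue LEDs (450 nm), rt, Ar
Reagents that add atoms: none
Why: The excited iridium catalyst should oxidize the carboxylate, which loses CO2 to give the tertiary α-aryloxy radical at the future C2; this adds to the terminal carbon of the ortho vinyl group (future C3) to give a benzylic radical at C4, and cobalt(II), formed when the reduced iridium catalyst reduces cobalt(III), removes a hydrogen atom from C3 to deliver the C3=C4 alkene and a cobalt hydride that releases H2 on protonation. The closest known reaction type is the intermolecular photoredox/cobaloxime decarboxylative Heck-type coupling of aliphatic carboxylic acids with styrenes, here run intramolecularly. The pyran ring is closed in 6-endo-trig radical mode, and no stereocentre is formed. The step needs 6-endo over 5-exo closure, which the unsubstituted vinyl terminus and the benzylic radical stabilized by the trioxygenated arene should secure, since 5-exo attack would place a primary radical next to a quaternary carbon. It also needs cyclization to outrun cobalt capture of the tertiary radical, which intramolecularity and low cobalt loading favour, and oxidation of the carboxylate rather than the phenol, which the sub-stoichiometric mild base secures by leaving the chelated phenol protonated.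

Step 5
Reactants: 8 1-(5-hydroxy-7-methoxy-2,2-dimethyl-2H-chromen-6-yl)ethan-1-one; 9 benzoyl chloride
Product: 10 1-(5-hydroxy-7-methoxy-2,2-dimethyl-2H-chromen-6-yl)-3-phenylpropane-1,3-dione
Conditions: LiHMDS (3.3 equiv), THF, −78 °C; then 9 (1.05 equiv), −78 °C to rt; aq NH4Cl
Reagents that add atoms: benzoyl chloride (compound 9), O=C(Cl)c1ccccc1
Why: Crossed Claisen-type C-acylation of the lithium phenoxide/enolate dianion should give the β-diketone directly, the third equivalent of base deprotonating the product, and the chromene alkene is inert to these conditions.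

Compound list
1 | 2',4'-dihydroxy-6'-methoxyacetophenone | CC(=O)c1c(O)cc(O)cc1OC | starting material
2 | ethyl 2-bromo-2-methylpropanoate | CCOC(=O)C(C)(C)Br | starting material
3 | ethyl 2-(4-acetyl-3-hydroxy-5-methoxyphenoxy)-2-methylpropanoate | CCOC(=O)C(C)(C)Oc1cc(O)c(C(C)=O)c(OC)c1 | intermediate
4 | ethyl 2-(4-acetyl-3-hydroxy-2-iodo-5-methoxyphenoxy)-2-methylpropanoate | CCOC(=O)C(C)(C)Oc1cc(OC)c(C(C)=O)c(O)c1I | intermediate
5 | 4,4,5,5-tetramethyl-2-vinyl-1,3,2-dioxaborolane | C=CB1OC(C)(C)C(C)(C)O1 | starting material
6 | ethyl 2-(4-acetyl-2-ethenyl-3-hydroxy-5-methoxyphenoxy)-2-methylpropanoate | CCOC(=O)C(C)(C)Oc1cc(OC)c(C(C)=O)c(O)c1C=C | intermediate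
7 | 2-(4-acetyl-2-ethenyl-3-hydroxy-5-methoxyphenoxy)-2-methylpropanoic acid | OC(=O)C(C)(C)Oc1cc(OC)c(C(C)=O)c(O)c1C=C | intermediate
8 | 1-(5-hydroxy-7-methoxy-2,2-dimethyl-2H-chromen-6-yl)ethan-1-one | COc1cc2c(c(O)c1C(C)=O)C=CC(C)(C)O2 | intermediate
9 | benzoyl chloride | O=C(Cl)c1ccccc1 | starting material
10 | 1-(5-hydroxy-7-methoxy-2,2-dimethyl-2H-chromen-6-yl)-3-phenylpropane-1,3-dione | COc1cc2c(c(O)c1C(=O)CC(=O)c1ccccc1)C=CC(C)(C)O2 | target

Total step count: 5. Longest linear sequence: 5 steps (1 → 3 → 4 → 7 → 8 → 10).

Steps most likely to fail

Step 4. The tertiary radical may be intercepted by cobalt before it cyclizes and be dehydrogenated towards an isopropenyl ether, or the excited photocatalyst may oxidize the phenol or the electron-rich product. The fallback changes the activation from oxidative to reductive. It sets out from acid 7, which would be esterified with N-hydroxyphthalimide (DIC, cat. DMAP, CH2Cl2) to the redox-active ester 1,3-dioxoisoindolin-2-yl 2-(4-acetyl-2-ethenyl-3-hydroxy-5-methoxyphenoxy)-2-methylpropanoate F1. Blue-light irradiation of F1 with Pd(PPh3)2Cl2/Xantphos and K2CO3 in DMA should give a palladium-mediated intramolecular decarboxylative Heck cyclization. This passes through the same C2 radical and 6-endo addition, followed by β-hydride elimination from the benzylpalladium species. It comes back to the route at chromene 8.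

Step 2. Regiocontrol of the iodination may be lost through attack para to the phenol, between the two ether oxygens, or through over-iodination. The fallback installs the carbon substituent by a phenol-directed reaction that can only occur ortho to the free OH. It sets out from ester 3, which would undergo magnesium-mediated ortho-formylation (MgCl2, Et3N, paraformaldehyde, MeCN, reflux) to ethyl 2-(4-acetyl-2-formyl-3-hydroxy-5-methoxyphenoxy)-2-methylpropanoate F2. Wittig methylenation of F2 (Ph3PCH3Br, KOtBu, 2.2 equiv, THF, 0 °C) should convert the aldehyde in preference to the hindered, phenoxide-deactivated ketone. It comes back to the route at vinyl ester 6, which is saponified to 7 under the second stage of step 3. This also avoids the cross-coupling of the hindered iodide.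

Step 5. O-acylation of the phenoxide may compete with C-acylation of the enolate, and double acylation is possible. The fallback moves the acyl group intramolecularly. It sets out from ketone 8, which would be O-benzoylated (benzoyl chloride, pyridine, rt) to 6-acetyl-7-methoxy-2,2-dimethyl-2H-chromen-5-yl benzoate F3. Baker–Venkataraman rearrangement of F3 (KOtBu, THF, rt, or KOH, pyridine, 50 °C) should transfer the benzoyl group to the enolate carbon. It comes back to the route at target 10.

Further compounds
F1 | step 4 | 1,3-dioxoisoindolin-2-yl 2-(4-acetyl-2-ethenyl-3-hydroxy-5-methoxyphenoxy)-2-methylpropanoate | CC(=O)c1c(OC)cc(OC(C)(C)C(=O)ON2C(=O)c3ccccc3C2=O)c(C=C)c1O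
F2 | step 2 | ethyl 2-(4-acetyl-2-formyl-3-hydroxy-5-methoxyphenoxy)-2-methylpropanoate | CCOC(=O)C(C)(C)Oc1cc(OC)c(C(C)=O)c(O)c1C=O
F3 | step 5 | 6-acetyl-7-methoxy-2,2-dimethyl-2H-chromen-5-yl benzoate | COc1cc2c(c(OC(=O)c3ccccc3)c1C(C)=O)C=CC(C)(C)O2
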